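**Retrosynthetic overview**

1. Locants follow the dihydronaphthalene of the target: C1 vinylic CH, C2 aroyl-bearing carbon, C3 stereocenter, C4 CH2, C4a/C8a ring fusion, C6 OMe, C7 OH. Ring A is the fused guaiacol ring, ring B the carbocycle.
2. Target ⇐ debenzylation ⇐ enone alcohol ⇐ (LiBH4, then MnO2) ⇐ ring B imide, which carries the C3 stereocenter and comes from one flask.
3. Key disconnections C3–C4 and C1–C8a: a (3+3) annulation of a vanillyl bromide (C4 electrophile, C8a nucleophile) with a chiral imide enolate that carries C1=C2 as a vinylogous amide (C3 nucleophile, C1 latent electrophile).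
4. Enabling feature: C8a of ring A is para to the C6 methoxy group and ortho to the benzylic C4, and the C1=C2–C(=O)Ar enone of ring B is the elimination product of a masked C1 aldehyde. The vinylogous amide masks that aldehyde, leaves C2 without hydrogen so that only C3 is enolized, and is the electrophile for ring closure.
5. Ring order: both aromatic rings are bought; ring B is the only ring formed (step 6); the oxazolidinone ring is temporary and leaves in step 7.

Key step: step 6

Remark: the four starting materials are taken as purchased; the E geometry drawn for the vinylogous amide is of no consequence, since that double bond is re-formed in step 6.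

**Route**

Step 1
Reactants: 1 (4R)-4-benzyl-1,3-oxazolidin-2-one; 2 pent-4-enoyl chloride
Product: 3 (4R)-4-benzyl-3-(pent-4-enoyl)-1,3-oxazolidin-2-one
Conditions: Et3N, DMAP (cat.), CH2Cl2, 0 °C to rt
Reagents that add atoms: none
Why: N-acylation of the oxazolidinone by the acid chloride (nucleophilic acyl substitution with DMAP catalysis) should attach the auxiliary without touching its stereocenter.

Step 2
Reactants: 3 (4R)-4-benzyl-3-(pent-4-enoyl)-1,3-oxazolidin-2-one
Product: 5 (4R)-4-benzyl-3-(4-oxobutanoyl)-1,3-oxazolidin-2-one, via ozonide 4 (not isolated)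
Conditions: O3, CH2Cl2, −78 °C; then PPh3, −78 °C to rt
Reagents that add atoms: ozone, [O-][O+]=O
Why: Ozonolysis with reductive work-up (Criegee mechanism) should cleave the terminal alkene to the aldehyde while the imide is inert to ozone and phosphine.

Step 3
Reactants: 6 4-(benzyloxy)-3-methoxybenzoic acid
Product: 7 4-(benzyloxy)-3-methoxybenzoyl chloride
Conditions: (COCl)2, DMF (cat.), CH2Cl2, 0 °C to rt
Reagents that add atoms: oxalyl chloride, O=C(Cl)C(Cl)=O
Why: Acid chloride formation through the Vilsmeier-type chloroiminium catalyst is standard and leaves the aryl ethers untouched.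

Step 4
Reactants: 5 (4R)-4-benzyl-3-(4-oxobutanoyl)-1,3-oxazolidin-2-one; 7 4-(benzyloxy)-3-methoxybenzoyl chloride
Product: 9 (4R)-4-benzyl-3-{(3E)-3-[4-(benzyloxy)-3-methoxybenzoyl]-4-(morpholin-4-yl)but-3-enoyl}-1,3-oxazolidin-2-one, via enamine 8 (not isolated)
Conditions: morpholine, 4 Å molecular sieves, CH2Cl2, 0 °C; then Et3N, 7, 0 °C to rt
Reagents that add atoms: morpholine, C1COCCN1
Why: Stork enamine acylation should C-acylate the enamine β-carbon (the future C2) and, after loss of the C2 proton, give the push-pull vinylogous amide, whose conjugation drives the reaction; no stereocenter is formed.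

Step 5
Reactants: 10 [4-(benzyloxy)-3-methoxyphenyl]methanol
Product: 11 1-(benzyloxy)-4-(bromomethyl)-2-methoxybenzene
Conditions: PBr3, Et2O, 0 °C
Reagents that add atoms: phosphorus tribromide, BrP(Br)Br
Why: SN2 bromination of a primary benzylic alcohol through its phosphite ester is reliable and the product is used at once because electron-rich benzylic bromides ionize easily.

Step 6
Reactants: 9 (4R)-4-benzyl-3-{(3E)-3-[4-(benzyloxy)-3-methoxybenzoyl]-4-(morpholin-4-yl)but-3-enoyl}-1,3-oxazolidin-2-one; 11 1-(benzyloxy)-4-(bromomethyl)-2-methoxybenzene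
Product: 14 (4R)-4-benzyl-3-{[(3R)-7-(benzyloxy)-2-[4-(benzyloxy)-3-methoxybenzoyl]-6-methoxy-3,4-dihydronaphthalen-3-yl]carbonyl}-1,3-oxazolidin-2-one, via sodium enolate 12 (not isolated), via benzylated imide 13 (not isolated)
Conditions: NaN(SiMe3)2, THF, −78 °C; 11, −78 to −30 °C; then CF3CO2H, CH2Cl2, −30 °C to rt (one flask)
Reagents that add atoms: none
Why: NaN(SiMe3)2 should deprotonate only C3, α to the imide, because the vinylogous amide leaves C2 without hydrogen and is too electron-rich to be attacked by the enolate, and the chelated Z-enolate 12 is benzylated by 11 at C3 in an Evans asymmetric alkylation (SN2), which forms the C3–C4 bond. Acidification then O-protonates the vinylogous amide of 13 to a vinylogous iminium ion that is attacked at C1 by C8a of ring A, and β-elimination of morpholine restores the C1=C2 enone, which forms the C1–C8a bond; the closest known reaction type is the Bougault cyclodehydration of α-formyl (hydroxymethylene) carbonyl compounds carrying a 2-arylethyl chain, a Friedel–Crafts alkenylation by addition–elimination. Ring B closes as a six-membered ring, 6-endo-trig with respect to the C1=C2 bond (6-exo-trig if counted on the C1=N iminium form). The only new stereocenter, C3, is controlled by the auxiliary: its benzyl group shields one face of the chelated enolate, the bromide enters anti to it, and with the (4R)-auxiliary this should give the R configuration at C3, the descriptor being opposite to that of the familiar α-methyl cases only because the alkenyl carbon C2 outranks the incoming benzylic carbon. The step needs C- over O- and α- over γ-alkylation (secured by the soft benzylic bromide and the amino donor at C1), closure at C8a and not at C5 (C8a is para to the C6 methoxy group and unhindered, C5 is flanked by two substituents), and retention of the C3 configuration (the ring closure runs under acid, where C3–H is not ionized).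

Step 7
Reactants: 14 (4R)-4-benzyl-3-{[(3R)-7-(benzyloxy)-2-[4-(benzyloxy)-3-methoxybenzoyl]-6-methoxy-3,4-dihydronaphthalen-3-yl]carbonyl}-1,3-oxazolidin-2-one
Product: 15 [(3R)-7-(benzyloxy)-2-{[4-(benzyloxy)-3-methoxyphenyl](hydroxy)methyl}-6-methoxy-3,4-dihydronaphthalen-3-yl]methanol (both carbinol epimers)
Conditions: LiBH4, MeOH, THF, 0 °C; neutral work-up (aqueous Rochelle salt)
Reagents that add atoms: none
Why: Reductive cleavage of the Evans imide by LiBH4 (hydride attack at the exocyclic carbonyl, release of the auxiliary) should run with 1,2-reduction of the hindered aryl enone ketone, C3 staying untouched and the new carbinol center being of no consequence because it is oxidized in step 8.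

Step 8
Reactants: 15 [(3R)-7-(benzyloxy)-2-{[4-(benzyloxy)-3-methoxyphenyl](hydroxy)methyl}-6-methoxy-3,4-dihydronaphthalen-3-yl]methanol
Product: 16 [4-(benzyloxy)-3-methoxyphenyl][(3R)-7-(benzyloxy)-3-(hydroxymethyl)-6-methoxy-3,4-dihydronaphthalen-2-yl]methanone
Conditions: MnO2 (activated, excess), CH2Cl2, rt
Reagents that add atoms: none
Why: MnO2 oxidation is selective for the secondary alcohol that is both allylic and benzylic and should leave the saturated primary alcohol and the C3 center alone.

Step 9
Reactants: 16 [4-(benzyloxy)-3-methoxyphenyl][(3R)-7-(benzyloxy)-3-(hydroxymethyl)-6-methoxy-3,4-dihydronaphthalen-2-yl]methanone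
Product: 17 (4-hydroxy-3-methoxyphenyl)[(3R)-7-hydroxy-3-(hydroxymethyl)-6-methoxy-3,4-dihydronaphthalen-2-yl]methanone
Conditions: BCl3, pentamethylbenzene, CH2Cl2, −78 °C; then MeOH
Reagents that add atoms: none
Why: Lewis acid cleavage of the two aryl benzyl ethers with a non-basic cation scavenger should spare the C1=C2 alkene, the ketone and the methyl ethers, which a hydrogenolysis would not.

**Compound list**

1 | (4R)-4-benzyl-1,3-oxazolidin-2-one | O=C1N[C@H](Cc2ccccc2)CO1 | starting material
2 | pent-4-enoyl chloride | C=CCCC(=O)Cl | starting material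
3 | (4R)-4-benzyl-3-(pent-4-enoyl)-1,3-oxazolidin-2-one | C=CCCC(=O)N1[C@H](Cc2ccccc2)COC1=O | intermediate
4 | (4R)-4-benzyl-3-[3-(1,2,4-trioxolan-3-yl)propanoyl]-1,3-oxazolidin-2-one (ozonide) | O=C(CCC1OCOO1)N1[C@H](Cc2ccccc2)COC1=O | intermediate (not isolated)
5 | (4R)-4-benzyl-3-(4-oxobutanoyl)-1,3-oxazolidin-2-one | O=CCCC(=O)N1[C@H](Cc2ccccc2)COC1=O | intermediate
6 | 4-(benzyloxy)-3-methoxybenzoic acid | COc1cc(C(=O)O)ccc1OCc1ccccc1 | starting material
7 | 4-(benzyloxy)-3-methoxybenzoyl chloride | COc1cc(C(=O)Cl)ccc1OCc1ccccc1 | intermediate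
8 | (4R)-4-benzyl-3-[(3E)-4-(morpholin-4-yl)but-3-enoyl]-1,3-oxazolidin-2-one (enamine) | O=C(C/C=C/N1CCOCC1)N1[C@H](Cc2ccccc2)COC1=O | intermediate (not isolated)
9 | (4R)-4-benzyl-3-{(3E)-3-[4-(benzyloxy)-3-methoxybenzoyl]-4-(morpholin-4-yl)but-3-enoyl}-1,3-oxazolidin-2-one | O=C(C/C(C(=O)c1ccc(OCc2ccccc2)c(OC)c1)=C\N1CCOCC1)N1[C@H](Cc2ccccc2)COC1=O | intermediate
10 | [4-(benzyloxy)-3-methoxyphenyl]methanol | COc1cc(CO)ccc1OCc1ccccc1 | starting material
11 | 1-(benzyloxy)-4-(bromomethyl)-2-methoxybenzene | COc1cc(CBr)ccc1OCc1ccccc1 | intermediate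
12 | sodium (Z)-enolate of 9 | [Na+].[O-]/C(N1[C@H](Cc2ccccc2)COC1=O)=C\C(C(=O)c1ccc(OCc2ccccc2)c(OC)c1)=C/N1CCOCC1 | intermediate (not isolated)
13 | (4R)-4-benzyl-3-{(2R,3E)-3-[4-(benzyloxy)-3-methoxybenzoyl]-2-[4-(benzyloxy)-3-methoxybenzyl]-4-(morpholin-4-yl)but-3-enoyl}-1,3-oxazolidin-2-one | O=C([C@H](Cc1ccc(OCc2ccccc2)c(OC)c1)/C(C(=O)c1ccc(OCc2ccccc2)c(OC)c1)=C\N1CCOCC1)N1[C@H](Cc2ccccc2)COC1=O | intermediate (not isolated)
14 | (4R)-4-benzyl-3-{[(3R)-7-(benzyloxy)-2-[4-(benzyloxy)-3-methoxybenzoyl]-6-methoxy-3,4-dihydronaphthalen-3-yl]carbonyl}-1,3-oxazolidin-2-one | COc1cc(C(=O)C2=Cc3cc(OCc4ccccc4)c(OC)cc3C[C@H]2C(=O)N2[C@H](Cc3ccccc3)COC2=O)ccc1OCc1ccccc1 | intermediate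
15 | [(3R)-7-(benzyloxy)-2-{[4-(benzyloxy)-3-methoxyphenyl](hydroxy)methyl}-6-methoxy-3,4-dihydronaphthalen-3-yl]methanol (both carbinol epimers) | COc1cc(C(O)C2=Cc3cc(OCc4ccccc4)c(OC)cc3C[C@H]2CO)ccc1OCc1ccccc1 | intermediate
16 | [4-(benzyloxy)-3-methoxyphenyl][(3R)-7-(benzyloxy)-3-(hydroxymethyl)-6-methoxy-3,4-dihydronaphthalen-2-yl]methanone | COc1cc(C(=O)C2=Cc3cc(OCc4ccccc4)c(OC)cc3C[C@H]2CO)ccc1OCc1ccccc1 | intermediate
17 | (4-hydroxy-3-methoxyphenyl)[(3R)-7-hydroxy-3-(hydroxymethyl)-6-methoxy-3,4-dihydronaphthalen-2-yl]methanone | COc1cc(C(=O)C2=Cc3cc(O)c(OC)cc3C[C@H]2CO)ccc1O | target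

**Step count and risks**

Total steps: 9. Longest linear sequence: 7 steps (steps 1, 2, 4, 6, 7, 8, 9).

Steps most likely to fail:

1. Step 6. In the acid stage the imide carbonyl oxygen may capture the activated C1 faster than ring A does (five-membered O-cyclization), the closure may stay incomplete in the THF-containing medium, and the base-sensitive product may lose its C3 configuration by migration of the C1=C2 bond. The fallback sets out from 9 and 11 and returns at 16. The alkylation is run alone (NaN(SiMe3)2, THF, −78 °C, neutral quench) and benzylated imide 13 is isolated. LiBH4 (THF, MeOH, 0 °C) then reduces only the imide, the vinylogous amide being inert to borohydride, and gives (2E,3R)-1-[4-(benzyloxy)-3-methoxyphenyl]-3-[4-(benzyloxy)-3-methoxybenzyl]-4-hydroxy-2-(morpholin-4-ylmethylidene)butan-1-one F1. CF3CO2H in CH2Cl2 then closes the primary alcohol onto C1 to [4-(benzyloxy)-3-methoxyphenyl]{(4R)-4-[4-(benzyloxy)-3-methoxybenzyl]-4,5-dihydrofuran-3-yl}methanone F2, a cyclic vinylogous ester that ring A should open at C1 by Friedel–Crafts addition–elimination. This frees the CH2OH group and gives 16 directly, so that steps 7 and 8 are not needed and O-capture becomes productive.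

2. Step 7. Hydride may be delivered in the conjugate sense to the enone, and the basic medium may shift the C1=C2 bond toward C3 while the imide is still in place, which would erase the stereocenter. The fallback sets out from 14 and returns at 15. A Luche reduction (NaBH4, CeCl3·7H2O, MeOH–THF, −40 °C) first converts the ketone 1,2-selectively under non-basic conditions to (4R)-4-benzyl-3-{[(3R)-7-(benzyloxy)-2-{[4-(benzyloxy)-3-methoxyphenyl](hydroxy)methyl}-6-methoxy-3,4-dihydronaphthalen-3-yl]carbonyl}-1,3-oxazolidin-2-one F3, which no longer has an enone. LiBH4 (THF, MeOH, 0 °C) then cleaves the auxiliary to give 15.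

3. Step 4. Aminolysis of the imide by the secondary amine, self-condensation of the imide aldehyde, or acylation at nitrogen in place of carbon may erode the enamine acylation. The fallback sets out from 7 and returns at 9 and keeps the imide away from the amine. Purchased methyl 4-oxobutanoate F4 is condensed with morpholine (4 Å molecular sieves, CH2Cl2) to methyl (3E)-4-(morpholin-4-yl)but-3-enoate F5. This is acylated with 7 (Et3N, CH2Cl2, 0 °C) to methyl (3E)-3-[4-(benzyloxy)-3-methoxybenzoyl]-4-(morpholin-4-yl)but-3-enoate F6. LiOH (THF–H2O, rt) gives (3E)-3-[4-(benzyloxy)-3-methoxybenzoyl]-4-(morpholin-4-yl)but-3-enoic acid F7, and pivaloyl chloride/Et3N, then 1 and LiCl (THF, −20 °C to rt), attach the auxiliary to give 9.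

**Further compounds**

F1 | step 6 | (2E,3R)-1-[4-(benzyloxy)-3-methoxyphenyl]-3-[4-(benzyloxy)-3-methoxybenzyl]-4-hydroxy-2-(morpholin-4-ylmethylidene)butan-1-one | OC[C@H](Cc1ccc(OCc2ccccc2)c(OC)c1)/C(C(=O)c1ccc(OCc2ccccc2)c(OC)c1)=C\N1CCOCC1
F2 | step 6 | [4-(benzyloxy)-3-methoxyphenyl]{(4R)-4-[4-(benzyloxy)-3-methoxybenzyl]-4,5-dihydrofuran-3-yl}methanone | O=C(C1=COC[C@@H]1Cc1ccc(OCc2ccccc2)c(OC)c1)c1ccc(OCc2ccccc2)c(OC)c1
F3 | step 7 | (4R)-4-benzyl-3-{[(3R)-7-(benzyloxy)-2-{[4-(benzyloxy)-3-methoxyphenyl](hydroxy)methyl}-6-methoxy-3,4-dihydronaphthalen-3-yl]carbonyl}-1,3-oxazolidin-2-one | COc1cc(C(O)C2=Cc3cc(OCc4ccccc4)c(OC)cc3C[C@H]2C(=O)N2[C@H](Cc3ccccc3)COC2=O)ccc1OCc1ccccc1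
F4 | step 4 | methyl 4-oxobutanoate (purchased) | COC(=O)CCC=O
F5 | step 4 | methyl (3E)-4-(morpholin-4-yl)but-3-enoate | COC(=O)C/C=C/N1CCOCC1
F6 | step 4 | methyl (3E)-3-[4-(benzyloxy)-3-methoxybenzoyl]-4-(morpholin-4-yl)but-3-enoate | COC(=O)C/C(C(=O)c1ccc(OCc2ccccc2)c(OC)c1)=C\N1CCOCC1
F7 | step 4 | (3E)-3-[4-(benzyloxy)-3-methoxybenzoyl]-4-(morpholin-4-yl)but-3-enoic acid | OC(=O)C/C(C(=O)c1ccc(OCc2ccccc2)c(OC)c1)=C\N1CCOCC1
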